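## Retrosynthetic overview

1. Locants are those of the target tetralone (C1 ketone, C3 carbinol, C4a/C8a ring fusion, C5 pyranonyl, C6 isopentyl, C8 phenol); the benzene ring is ring A and the carbocycle holding C1–C4 is ring B.
2. The strategy rests on the substitution pattern of ring A: the carbon substituent at C5 is para to the C8 oxygen, with isopentyl at C6 and hydrogen at C7. This is the para pattern formed when a 2-oxygenated diene (C7=C8–C8a=C4a, built on ring B) adds to a β-alkyl ynoate (C5≡C6) and the adduct is dehydrogenated.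
3. Disconnections: the pyranone comes from the C5 carboxylic acid and an acetoacetate-dioxinone dienolate (acylation, then acylketene cyclisation); ring A from a 2-silyloxydiene and allyl 6-methylhept-2-ynoate (Diels–Alder, DDQ); the diene from (R)-5-silyloxycyclohex-2-enone (α-iodination, 1,2-reduction, Stille acetylation, enol silylation); the enone from cis,cis-cyclohexane-1,3,5-triol by lipase desymmetrisation.
4. Design choices: C1 passes through the cycloaddition as a triethylsilyl ether, so there is no enone to dimerise and no β-silyloxy ketone to eliminate. The C8 oxygen is a silyl enol ether that becomes an aryl silyl ether, removable at the end by fluoride instead of a Lewis acid that would dehydrate the 3-hydroxytetralone. The ester is allyl, cleavable although di-ortho-substituted.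
5. Ring order: ring B (from the triol), ring A (step 10), pyranone (step 13); the single stereocentre C3 is set in step 2.

Key step: step 10

Assumption: Candida antarctica lipase B is taken to acetylate the R-configured carbinol of the meso diol, the usual sense for secondary alcohols, which leads to the R enone and hence to R at C3.

## Route

Step 1
Reactants: 1 cis,cis-cyclohexane-1,3,5-triol
Product: 2 cis,cis-5-(tert-butyldimethylsilyloxy)cyclohexane-1,3-diol (meso)
Conditions: TBSCl (0.9 equiv), imidazole, DMF, 0 °C → rt; unreacted triol recovered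
Reagents that add atoms: tert-butyldimethylsilyl chloride, CC(C)(C)[Si](C)(C)Cl
Why: Statistical monosilylation of one of three equivalent hydroxyls with a deficiency of silyl chloride should give the meso mono-ether, so no stereochemistry is at stake yet.

Step 2
Reactants: 2 cis,cis-5-(tert-butyldimethylsilyloxy)cyclohexane-1,3-diol
Product: 3 (1R,3S,5S)-3-(tert-butyldimethylsilyloxy)-5-hydroxycyclohexyl acetate
Conditions: Novozym 435 (immobilised Candida antarctica lipase B), vinyl acetate, THF, 30 °C
Reagents that add atoms: vinyl acetate, CC(=O)OC=C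
Why: Lipase-catalysed desymmetrisation of the meso diol by irreversible transesterification should acetylate the R carbinol selectively, which fixes the absolute configuration of the ring and thereby the later C3 centre.

Step 3
Reactants: 3 (1R,3S,5S)-3-(tert-butyldimethylsilyloxy)-5-hydroxycyclohexyl acetate
Product: 5 (R)-5-(tert-butyldimethylsilyloxy)cyclohex-2-en-1-one, via acetoxy ketone 4 (not isolated)
Conditions: nPr4N[RuO4] (5 mol %), NMO, 4 Å MS, CH2Cl2, rt; then DBU, 0 °C
Reagents that add atoms: none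
Why: Ley–Griffith oxidation of the free carbinol gives a β-acetoxy ketone that should lose acetate by E1cB elimination far faster than the silyloxy group on the other β-carbon, so the silyloxy carbon becomes C5 of the enone with R configuration.

Step 4
Reactants: 5 (R)-5-(tert-butyldimethylsilyloxy)cyclohex-2-en-1-one
Product: 6 (R)-5-(tert-butyldimethylsilyloxy)-2-iodocyclohex-2-en-1-one
Conditions: I2, pyridine/CH2Cl2 (1:1), 0 °C → rt
Reagents that add atoms: iodine, II
Why: α-Iodination of the enone by a Baylis–Hillman-type sequence (pyridine conjugate addition, iodination of the enolate, elimination) is mild enough that the β-silyloxy group should not eliminate.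

Step 5
Reactants: 6 (R)-5-(tert-butyldimethylsilyloxy)-2-iodocyclohex-2-en-1-one
Product: 7 (1R,5R)-5-(tert-butyldimethylsilyloxy)-2-iodocyclohex-2-en-1-ol
Conditions: NaBH4, CeCl3·7H2O, MeOH, −78 °C
Reagents that add atoms: none
Why: Luche 1,2-reduction with axial hydride delivery should give mainly the cis allylic alcohol, by analogy with other 5-substituted cyclohexenones, and any trans epimer is harmless because this carbon is re-oxidised in step 15.

Step 6
Reactants: 7 (1R,5R)-5-(tert-butyldimethylsilyloxy)-2-iodocyclohex-2-en-1-ol; 8 tributyl(1-ethoxyvinyl)stannane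
Product: 10 1-[(4R,6R)-4-(tert-butyldimethylsilyloxy)-6-hydroxycyclohex-1-en-1-yl]ethan-1-one, via ethoxydiene 9 (not isolated)
Conditions: Pd(PPh3)4 (5 mol %), CuI (10 mol %), DMF, 50 °C; then aq. oxalic acid, THF, rt
Reagents that add atoms: water, O
Why: Copper-accelerated Stille coupling of the vinyl iodide tolerates the free hydroxyl, and the very acid-labile 2-ethoxydiene should hydrolyse under mild aqueous acid to the methyl ketone without touching the secondary silyl ether.

Step 7
Reactants: 10 1-[(4R,6R)-4-(tert-butyldimethylsilyloxy)-6-hydroxycyclohex-1-en-1-yl]ethan-1-one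
Product: 11 1-[(4R,6R)-4-(tert-butyldimethylsilyloxy)-6-(triethylsilyloxy)cyclohex-1-en-1-yl]ethan-1-one
Conditions: TESCl, imidazole, CH2Cl2, 0 °C
Reagents that add atoms: triethylsilyl chloride, CC[Si](Cl)(CC)CC
Why: Standard silylation of the allylic alcohol; the triethylsilyl group is chosen so that this oxygen (the future C1) can later be unmasked in the presence of the tert-butyldimethylsilyl ethers.

Step 8
Reactants: 11 1-[(4R,6R)-4-(tert-butyldimethylsilyloxy)-6-(triethylsilyloxy)cyclohex-1-en-1-yl]ethan-1-one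
Product: 12 (4R,6R)-4-(tert-butyldimethylsilyloxy)-1-[1-(tert-butyldimethylsilyloxy)ethenyl]-6-(triethylsilyloxy)cyclohex-1-ene
Conditions: TBSOTf, Et3N, CH2Cl2, −78 → 0 °C
Reagents that add atoms: tert-butyldimethylsilyl trifluoromethanesulfonate, CC(C)(C)[Si](C)(C)OS(=O)(=O)C(F)(F)F
Why: Soft enolisation of the conjugated methyl ketone on the methyl side with silyl triflate and amine is the standard entry to cross-conjugated 1-(1-silyloxyvinyl)cycloalkenes and should give the 2-silyloxydiene.

Step 9
Reactants: 13 5-methylhex-1-yne; 14 allyl chloroformate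
Product: 16 allyl 6-methylhept-2-ynoate, via lithium acetylide 15 (not isolated)
Conditions: n-BuLi, THF, −78 °C; then ClCO2allyl, −78 → 0 °C
Reagents that add atoms: none
Why: C-Acylation of the lithium acetylide with a chloroformate gives the ynoate, made as the allyl ester because the di-ortho-substituted benzoate formed later resists saponification but an allyl ester is cleaved at the allyl carbon.

Step 10
Reactants: 12 (4R,6R)-4-(tert-butyldimethylsilyloxy)-1-[1-(tert-butyldimethylsilyloxy)ethenyl]-6-(triethylsilyloxy)cyclohex-1-ene; 16 allyl 6-methylhept-2-ynoate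
Product: 18 allyl (1R,3R)-3,8-bis(tert-butyldimethylsilyloxy)-6-(3-methylbutyl)-1-(triethylsilyloxy)-1,2,3,4-tetrahydronaphthalene-5-carboxylate, via cyclohexadiene 17 (not isolated)
Conditions: 16 (4 equiv), BHT (cat.), PhMe, 150 °C (sealed tube); then DDQ (1.1 equiv), 0 °C → rt
Reagents that add atoms: none
Why: The electron-rich 2-silyloxydiene (C7=C8–C8a=C4a) and the ynoate should combine in a concerted, asynchronous normal-electron-demand [4+2] cycloaddition forming C4a–C5 and C6–C7, after which DDQ removes hydride from the doubly allylic C4a–H (the cation is stabilised as a silyloxocarbenium ion at C8) and a proton from C7, giving the benzene ring with the silyl ether retained. The closest known reaction type is the Diels–Alder reaction of 1-(1-silyloxyvinyl)cycloalkenes and other 2-silyloxydienes with acetylenic esters followed by quinone dehydrogenation to aryl silyl ethers. Ring A is closed by intermolecular cycloaddition across the C4a=C8a bond of ring B (annulation), first as a 1,4-cyclohexadiene and then as the arene. No stereocentre is created in the product: the transient C4a centre of 17 is erased on aromatisation and the C1 and C3 centres lie outside the reacting π-system. The step needs para regioselectivity (ester carbon to C4a, alkyl-bearing carbon to C7), which the C8 silyloxy group secures by placing the largest HOMO coefficient on C7 so that it pairs with the electrophilic β-carbon of the ynoate, the alkyl substitution at C4a acting in the same sense. Carrying C1 as a silyl ether keeps the diene free of an enone that could act as dienophile or heterodiene and leaves no β-silyloxy ketone to eliminate at 150 °C.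

Step 11
Reactants: 18 allyl (1R,3R)-3,8-bis(tert-butyldimethylsilyloxy)-6-(3-methylbutyl)-1-(triethylsilyloxy)-1,2,3,4-tetrahydronaphthalene-5-carboxylate
Product: 19 (1R,3R)-3,8-bis(tert-butyldimethylsilyloxy)-6-(3-methylbutyl)-1-(triethylsilyloxy)-1,2,3,4-tetrahydronaphthalene-5-carboxylic acid
Conditions: Pd(PPh3)4 (5 mol %), morpholine, THF, rt; aq. citric acid work-up
Reagents that add atoms: none
Why: Tsuji–Trost deallylation (π-allyl formation on zerovalent palladium, capture by morpholine) takes place at the allyl carbon and is therefore indifferent to the steric shielding of the carbonyl group, under neutral conditions that spare all three silyl ethers.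

Step 12
Reactants: 19 (1R,3R)-3,8-bis(tert-butyldimethylsilyloxy)-6-(3-methylbutyl)-1-(triethylsilyloxy)-1,2,3,4-tetrahydronaphthalene-5-carboxylic acid; 20 2,2,6-trimethyl-4H-1,3-dioxin-4-one
Product: 23 6-{2-[(1R,3R)-3,8-bis(tert-butyldimethylsilyloxy)-6-(3-methylbutyl)-1-(triethylsilyloxy)-1,2,3,4-tetrahydronaphthalen-5-yl]-2-oxoethyl}-2,2-dimethyl-4H-1,3-dioxin-4-one, via acid chloride 21 (not isolated), via lithium dienolate 22 (not isolated)
Conditions: 1-chloro-N,N,2-trimethylprop-1-en-1-amine (1.1 equiv), CH2Cl2, 0 °C → rt; 20 (2.5 equiv), LiN(SiMe3)2 (2.5 equiv), THF, −78 °C, then 21; aq. NH4Cl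
Reagents that add atoms: none
Why: The chloroenamine converts the acid to its chloride without releasing HCl, and Claisen-type γ-C-acylation of the dioxinone lithium dienolate (excess, since the product is more acidic) should give the keto-dioxinone; the substrate carries no ketone at C1 that could enolise and expel the C3 oxygen.

Step 13
Reactants: 23 6-{2-[(1R,3R)-3,8-bis(tert-butyldimethylsilyloxy)-6-(3-methylbutyl)-1-(triethylsilyloxy)-1,2,3,4-tetrahydronaphthalen-5-yl]-2-oxoethyl}-2,2-dimethyl-4H-1,3-dioxin-4-one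
Product: 25 4-hydroxy-6-[(1R,3R)-3,8-bis(tert-butyldimethylsilyloxy)-6-(3-methylbutyl)-1-(triethylsilyloxy)-1,2,3,4-tetrahydronaphthalen-5-yl]-2H-pyran-2-one, via acylketene 24 (not isolated)
Conditions: PhMe, 110 °C
Reagents that add atoms: none
Why: Thermal retro-[4+2] fragmentation of the dioxinone releases acetone and an acylketene, which the enol oxygen of the aryl ketone should trap intramolecularly to close the 4-hydroxy-2-pyranone ring.

Step 14
Reactants: 25 4-hydroxy-6-[(1R,3R)-3,8-bis(tert-butyldimethylsilyloxy)-6-(3-methylbutyl)-1-(triethylsilyloxy)-1,2,3,4-tetrahydronaphthalen-5-yl]-2H-pyran-2-one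
Product: 26 4-hydroxy-6-[(1R,3R)-3,8-bis(tert-butyldimethylsilyloxy)-1-hydroxy-6-(3-methylbutyl)-1,2,3,4-tetrahydronaphthalen-5-yl]-2H-pyran-2-one
Conditions: PPTS (0.2 equiv), MeOH/CH2Cl2 (1:1), 0 °C → rt
Reagents that add atoms: none
Why: Acid-catalysed methanolysis should cleave the secondary triethylsilyl ether much faster than the secondary alkyl and the aryl tert-butyldimethylsilyl ethers.

Step 15
Reactants: 26 4-hydroxy-6-[(1R,3R)-3,8-bis(tert-butyldimethylsilyloxy)-1-hydroxy-6-(3-methylbutyl)-1,2,3,4-tetrahydronaphthalen-5-yl]-2H-pyran-2-one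
Product: 27 (3R)-3,8-bis(tert-butyldimethylsilyloxy)-5-(4-hydroxy-2-oxo-2H-pyran-6-yl)-6-(3-methylbutyl)-3,4-dihydronaphthalen-1(2H)-one
Conditions: activated MnO2 (excess), CH2Cl2, rt
Reagents that add atoms: none
Why: Activated MnO2 oxidises benzylic alcohols under neutral heterogeneous conditions that should leave the acidic pyranone enol and the β-silyloxy ketone product untouched, and both C1 epimers converge on the same ketone.

Step 16
Reactants: 27 (3R)-3,8-bis(tert-butyldimethylsilyloxy)-5-(4-hydroxy-2-oxo-2H-pyran-6-yl)-6-(3-methylbutyl)-3,4-dihydronaphthalen-1(2H)-one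
Product: 28 (3R)-3,8-dihydroxy-5-(4-hydroxy-2-oxo-2H-pyran-6-yl)-6-(3-methylbutyl)-3,4-dihydronaphthalen-1(2H)-one (CNP0134824.1)
Conditions: HF·pyridine, pyridine, THF, 0 °C → rt
Reagents that add atoms: none
Why: Buffered fluoride desilylation should free the peri phenol and the C3 alcohol without the base or Lewis acid that would trigger β-elimination and aromatisation to a naphthol, and the C3 centre is not touched.

## Compound list

1 | cis,cis-cyclohexane-1,3,5-triol | O[C@H]1C[C@@H](O)C[C@@H](O)C1 | starting material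
2 | cis,cis-5-(tert-butyldimethylsilyloxy)cyclohexane-1,3-diol (meso) | CC(C)(C)[Si](C)(C)O[C@H]1C[C@@H](O)C[C@@H](O)C1 | intermediate
3 | (1R,3S,5S)-3-(tert-butyldimethylsilyloxy)-5-hydroxycyclohexyl acetate | CC(C)(C)[Si](C)(C)O[C@H]1C[C@@H](O)C[C@@H](OC(C)=O)C1 | intermediate
4 | (1S,3R)-3-(tert-butyldimethylsilyloxy)-5-oxocyclohexyl acetate (not isolated) | CC(C)(C)[Si](C)(C)O[C@H]1CC(=O)C[C@@H](OC(C)=O)C1 | intermediate
5 | (R)-5-(tert-butyldimethylsilyloxy)cyclohex-2-en-1-one | CC(C)(C)[Si](C)(C)O[C@H]1CC(=O)C=CC1 | intermediate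
6 | (R)-5-(tert-butyldimethylsilyloxy)-2-iodocyclohex-2-en-1-one | CC(C)(C)[Si](C)(C)O[C@H]1CC(=O)C(I)=CC1 | intermediate
7 | (1R,5R)-5-(tert-butyldimethylsilyloxy)-2-iodocyclohex-2-en-1-ol | CC(C)(C)[Si](C)(C)O[C@H]1C[C@@H](O)C(I)=CC1 | intermediate
8 | tributyl(1-ethoxyvinyl)stannane | CCCC[Sn](CCCC)(CCCC)C(=C)OCC | starting material
9 | (1R,5R)-5-(tert-butyldimethylsilyloxy)-2-(1-ethoxyethenyl)cyclohex-2-en-1-ol (not isolated) | CC(C)(C)[Si](C)(C)O[C@H]1C[C@@H](O)C(C(=C)OCC)=CC1 | intermediate
10 | 1-[(4R,6R)-4-(tert-butyldimethylsilyloxy)-6-hydroxycyclohex-1-en-1-yl]ethan-1-one | CC(C)(C)[Si](C)(C)O[C@H]1C[C@@H](O)C(C(C)=O)=CC1 | intermediate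
11 | 1-[(4R,6R)-4-(tert-butyldimethylsilyloxy)-6-(triethylsilyloxy)cyclohex-1-en-1-yl]ethan-1-one | CC(C)(C)[Si](C)(C)O[C@H]1C[C@@H](O[Si](CC)(CC)CC)C(C(C)=O)=CC1 | intermediate
12 | (4R,6R)-4-(tert-butyldimethylsilyloxy)-1-[1-(tert-butyldimethylsilyloxy)ethenyl]-6-(triethylsilyloxy)cyclohex-1-ene (key-step diene) | CC(C)(C)[Si](C)(C)O[C@H]1C[C@@H](O[Si](CC)(CC)CC)C(C(=C)O[Si](C)(C)C(C)(C)C)=CC1 | intermediate
13 | 5-methylhex-1-yne | C#CCCC(C)C | starting material
14 | allyl chloroformate | C=CCOC(=O)Cl | starting material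
15 | (5-methylhex-1-yn-1-yl)lithium (not isolated) | [Li]C#CCCC(C)C | intermediate
16 | allyl 6-methylhept-2-ynoate (key-step dienophile) | C=CCOC(=O)C#CCCC(C)C | intermediate
17 | allyl (1R,3R)-3,8-bis(tert-butyldimethylsilyloxy)-6-(3-methylbutyl)-1-(triethylsilyloxy)-1,2,3,4,4a,7-hexahydronaphthalene-5-carboxylate, both C4a epimers (not isolated) | C=CCOC(=O)C1=C(CCC(C)C)CC(O[Si](C)(C)C(C)(C)C)=C2C1C[C@@H](O[Si](C)(C)C(C)(C)C)C[C@H]2O[Si](CC)(CC)CC | intermediate
18 | allyl (1R,3R)-3,8-bis(tert-butyldimethylsilyloxy)-6-(3-methylbutyl)-1-(triethylsilyloxy)-1,2,3,4-tetrahydronaphthalene-5-carboxylate (key-step product) | C=CCOC(=O)c1c(CCC(C)C)cc(O[Si](C)(C)C(C)(C)C)c2c1C[C@@H](O[Si](C)(C)C(C)(C)C)C[C@H]2O[Si](CC)(CC)CC | intermediate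
19 | (1R,3R)-3,8-bis(tert-butyldimethylsilyloxy)-6-(3-methylbutyl)-1-(triethylsilyloxy)-1,2,3,4-tetrahydronaphthalene-5-carboxylic acid | OC(=O)c1c(CCC(C)C)cc(O[Si](C)(C)C(C)(C)C)c2c1C[C@@H](O[Si](C)(C)C(C)(C)C)C[C@H]2O[Si](CC)(CC)CC | intermediate
20 | 2,2,6-trimethyl-4H-1,3-dioxin-4-one | CC1=CC(=O)OC(C)(C)O1 | starting material
21 | (1R,3R)-3,8-bis(tert-butyldimethylsilyloxy)-6-(3-methylbutyl)-1-(triethylsilyloxy)-1,2,3,4-tetrahydronaphthalene-5-carbonyl chloride (not isolated) | ClC(=O)c1c(CCC(C)C)cc(O[Si](C)(C)C(C)(C)C)c2c1C[C@@H](O[Si](C)(C)C(C)(C)C)C[C@H]2O[Si](CC)(CC)CC | intermediate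
22 | lithium 2,2-dimethyl-6-methylidene-6H-1,3-dioxin-4-olate (not isolated) | C=C1C=C(O[Li])OC(C)(C)O1 | intermediate
23 | 6-{2-[(1R,3R)-3,8-bis(tert-butyldimethylsilyloxy)-6-(3-methylbutyl)-1-(triethylsilyloxy)-1,2,3,4-tetrahydronaphthalen-5-yl]-2-oxoethyl}-2,2-dimethyl-4H-1,3-dioxin-4-one | CC1(C)OC(=O)C=C(CC(=O)c2c(CCC(C)C)cc(O[Si](C)(C)C(C)(C)C)c3c2C[C@@H](O[Si](C)(C)C(C)(C)C)C[C@H]3O[Si](CC)(CC)CC)O1 | intermediate
24 | 5-[(1R,3R)-3,8-bis(tert-butyldimethylsilyloxy)-6-(3-methylbutyl)-1-(triethylsilyloxy)-1,2,3,4-tetrahydronaphthalen-5-yl]pent-1-ene-1,3,5-trione (not isolated) | O=C=CC(=O)CC(=O)c1c(CCC(C)C)cc(O[Si](C)(C)C(C)(C)C)c2c1C[C@@H](O[Si](C)(C)C(C)(C)C)C[C@H]2O[Si](CC)(CC)CC | intermediate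
25 | 4-hydroxy-6-[(1R,3R)-3,8-bis(tert-butyldimethylsilyloxy)-6-(3-methylbutyl)-1-(triethylsilyloxy)-1,2,3,4-tetrahydronaphthalen-5-yl]-2H-pyran-2-one | Oc1cc(-c2c(CCC(C)C)cc(O[Si](C)(C)C(C)(C)C)c3c2C[C@@H](O[Si](C)(C)C(C)(C)C)C[C@H]3O[Si](CC)(CC)CC)oc(=O)c1 | intermediate
26 | 4-hydroxy-6-[(1R,3R)-3,8-bis(tert-butyldimethylsilyloxy)-1-hydroxy-6-(3-methylbutyl)-1,2,3,4-tetrahydronaphthalen-5-yl]-2H-pyran-2-one | Oc1cc(-c2c(CCC(C)C)cc(O[Si](C)(C)C(C)(C)C)c3c2C[C@@H](O[Si](C)(C)C(C)(C)C)C[C@H]3O)oc(=O)c1 | intermediate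
27 | (3R)-3,8-bis(tert-butyldimethylsilyloxy)-5-(4-hydroxy-2-oxo-2H-pyran-6-yl)-6-(3-methylbutyl)-3,4-dihydronaphthalen-1(2H)-one | Oc1cc(-c2c(CCC(C)C)cc(O[Si](C)(C)C(C)(C)C)c3c2C[C@@H](O[Si](C)(C)C(C)(C)C)CC3=O)oc(=O)c1 | intermediate
28 | (3R)-3,8-dihydroxy-5-(4-hydroxy-2-oxo-2H-pyran-6-yl)-6-(3-methylbutyl)-3,4-dihydronaphthalen-1(2H)-one (CNP0134824.1) | CC(C)CCc1cc(O)c2c(c1-c1cc(O)cc(=O)o1)C[C@@H](O)CC2=O | target

## Step count

Total steps: 16. Longest linear sequence: 15 steps (steps 1–8 and 10–16); step 9 is a one-step side branch.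

## Steps most likely to fail

**Step 10.** The β-alkyl ynoate is a weak dienophile. The cycloaddition may be so slow at 150 °C that the diene decomposes or oligomerises first, or regiocontrol may leak towards the meta isomer at that temperature. The fallback sets out from diene 12 and alkyne 13 and returns at acid 19. Alkyne 13 would be formylated (n-BuLi, then DMF, buffered aqueous quench) to 6-methylhept-2-ynal F1, a far more reactive dienophile with the same polarisation. F1 should add to 12 in toluene at 60–80 °C to give the cyclohexadiene carbaldehyde F2, which DDQ would dehydrogenate in the same flask to the aryl aldehyde F3. Pinnick oxidation (NaClO2, NaH2PO4, 2-methylbut-2-ene, t-BuOH/H2O) would then give acid 19.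

**Step 12.** The di-ortho-substituted acyl chloride is sterically shielded. The dienolate may be diverted to O-acylation, or the chloride may remain unreacted while the excess base attacks the silyl ethers. The fallback sets out from ester 18 and returns at keto-dioxinone 23. Reduction of 18 with i-Bu2AlH (CH2Cl2, −78 → 0 °C) would give the benzylic alcohol F4, and Dess–Martin periodinane with NaHCO3 would give the aldehyde F3 described under the first fallback. Vinylogous aldol addition of lithium dienolate 22 (THF, −78 °C) to this less hindered, more electrophilic carbonyl would give the carbinol F5 as a mixture of epimers. Dess–Martin oxidation of F5 would give 23.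

**Step 16.** Once the C1 ketone is present, loss of the C3 oxygen by β-elimination and aromatisation to a naphthol may compete with desilylation, or the secondary silyl ether may cleave incompletely under conditions mild enough to avoid this. The fallback sets out from pyranone 25 and returns at target 28. It inverts the last operations so that the ketone is formed only at the end. All three silyl groups of 25 would be removed with Bu4NF buffered with AcOH (THF, rt) to give the triol-phenol F6, which contains no ketone and cannot eliminate by this path. Chemoselective oxidation of the benzylic C1 carbinol of F6 with activated MnO2 (acetone/EtOAc, rt) should then give 28 directly, since the non-benzylic C3 alcohol is not oxidised under these conditions.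

## Further compounds

F1 | step 10 | 6-methylhept-2-ynal | O=CC#CCCC(C)C
F2 | step 10 | (1R,3R)-3,8-bis(tert-butyldimethylsilyloxy)-6-(3-methylbutyl)-1-(triethylsilyloxy)-1,2,3,4,4a,7-hexahydronaphthalene-5-carbaldehyde, both C4a epimers | O=CC1=C(CCC(C)C)CC(O[Si](C)(C)C(C)(C)C)=C2C1C[C@@H](O[Si](C)(C)C(C)(C)C)C[C@H]2O[Si](CC)(CC)CC
F3 | step 10 | (1R,3R)-3,8-bis(tert-butyldimethylsilyloxy)-6-(3-methylbutyl)-1-(triethylsilyloxy)-1,2,3,4-tetrahydronaphthalene-5-carbaldehyde | O=Cc1c(CCC(C)C)cc(O[Si](C)(C)C(C)(C)C)c2c1C[C@@H](O[Si](C)(C)C(C)(C)C)C[C@H]2O[Si](CC)(CC)CC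
F4 | step 12 | [(1R,3R)-3,8-bis(tert-butyldimethylsilyloxy)-6-(3-methylbutyl)-1-(triethylsilyloxy)-1,2,3,4-tetrahydronaphthalen-5-yl]methanol | OCc1c(CCC(C)C)cc(O[Si](C)(C)C(C)(C)C)c2c1C[C@@H](O[Si](C)(C)C(C)(C)C)C[C@H]2O[Si](CC)(CC)CC
F5 | step 12 | 6-{2-[(1R,3R)-3,8-bis(tert-butyldimethylsilyloxy)-6-(3-methylbutyl)-1-(triethylsilyloxy)-1,2,3,4-tetrahydronaphthalen-5-yl]-2-hydroxyethyl}-2,2-dimethyl-4H-1,3-dioxin-4-one, both carbinol epimers | CC1(C)OC(=O)C=C(CC(O)c2c(CCC(C)C)cc(O[Si](C)(C)C(C)(C)C)c3c2C[C@@H](O[Si](C)(C)C(C)(C)C)C[C@H]3O[Si](CC)(CC)CC)O1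
F6 | step 16 | 4-hydroxy-6-[(1R,3R)-1,3,8-trihydroxy-6-(3-methylbutyl)-1,2,3,4-tetrahydronaphthalen-5-yl]-2H-pyran-2-one | Oc1cc(-c2c(CCC(C)C)cc(O)c3c2C[C@@H](O)C[C@H]3O)oc(=O)c1
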